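## Structural features

Compound 22 is a dibenzylbutyrolactone lignan: one γ-lactone ring (O1, C2 carbonyl, C3, C4, C5) with a benzyl group on each of its two adjacent sp3 carbons. C3 holds benzylic C7 with ring A, a 2,4-dihydroxy-3-methoxyphenyl group, and C4 holds benzylic C7' with ring B, a 4-hydroxy-3-methoxyphenyl group. C3 and C4 are neighbouring stereocentres, both R, with the two benzyl groups trans on the ring. C3 is α to the lactone carbonyl and can be epimerised, trans being the more stable arrangement, whereas C4 is configurationally fixed and must be set absolutely. The fragile parts are the three free phenols, above all the electron-rich ring A with its hydroxyl ortho to C7, and the lactone, which opens with base and can be re-closed the wrong way round by a neighbouring hydroxyl. The real difficulty is C4: it carries only carbon and hydrogen, its three carbon substituents (C3, C5, C7') offer no polar handle for induction, and two different, unsymmetrically oxygenated arenes must be attached without ambiguity. The key step exploits that C5 and C7' are both CH2 groups on C4: joined through one oxygen they form an oxetane with two enantiotopic CH2 groups, and the carbonyl oxygen of an ester on C3 can open one of them and so become O1.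

## Logic of the disconnections

**22 to 21.** Bonds: the three aryl O–benzyl bonds (two on ring A, one on ring B). Reason: free phenols, especially those of ring A, would not survive base, zinc and nickel, or hot acid. Gain: one protecting group type and one neutral final operation. Demand: the hydrogenolysis must leave the lactone C5–O1 bond and both stereocentres alone, which it should, because C7 and C7' are benzylic C–C and not C–O positions.

**21 to 18.** Bond: C3–carboxyl; backwards, a tert-butoxycarbonyl group is put back on C3. Reason: C3 can be set by thermodynamics, and the extra ester is the second ester of a symmetric malonate. Gain: C3 needs no control, only C4 remains. Demand: the forward ester cleavage must spare three benzyl ethers, and decarboxylation plus equilibration must end at the trans lactone.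

**18 to 15 and 17.** Bond: C7'–C1 of ring B. Reason: an sp3–sp2 bond between a primary alkyl halide and an aryl halide can be made by reductive coupling without a preformed organometallic. Gain: ring B is removed completely and its substitution pattern is fixed by the bromine position in 17. Demand: the C7' radical must be captured by nickel faster than it is reduced, and C4 next to it must not be affected.

**15 to 14.** Bond: C7'–I, exchanged for C7'–OH. Reason: the alcohol is what the ring-forming step releases. Gain: none in skeleton. Demand: the conversion must be immediate and non-basic, because the free hydroxyl of 14 can migrate the acyl group between the two oxygen arms and scramble C4.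

**14 to 13 (key).** Bond: O1–C5; backwards, C5 is re-joined to the oxygen on C7' to make an oxetane and the lactone carbonyl reverts to a tert-butyl ester. Reason: tying C5 and C7' together makes them enantiotopic and removes both stereocentres. Gain: an achiral, mirror-symmetric precursor with one ring fewer. Demand: a chiral acid must select one of two enantiotopic CH2 groups for attack by a weak oxygen nucleophile.

**13 to 4 and 11.** Bond: C3–C7. Reason: a malonate carbon is the natural nucleophile for a benzylic electrophile. Gain: ring A is split off and the oxetane-bearing malonate is left. Demand: a quaternary carbon must form from a hindered enolate and a labile, very electron-rich benzylic halide.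

**4 to 3 to 1 and 2.** Bond: C3–C4, cut as a C=C bond after removal of the two hydrogens across it. Reason: 1 is a strongly electrophilic ketone and 2 a doubly activated methylene compound. Gain: two commercial materials. Demand: condensation and conjugate reduction must leave the oxetane and the acid-labile esters intact.

**11 to 9 to 8 to 6 to 5.** Bonds: C7–Cl back to C7–OH and C7=O, then C7–C1 of ring A, then the two O–benzyl bonds. Reason: 6 is symmetric, so its two activated positions are equivalent and formylation can give only the required 1,2,3,4-pattern. Gain: ring A comes from a commercial symmetric diphenol. Demand: the formylation must go ortho and para to the benzyloxy groups and not para to the hindered methoxy group, and the benzyl ethers must survive it.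

**17 to 16.** Bond: the O–benzyl bond on ring B. Reason: the phenol is masked in the same way as those of ring A so that one final step frees all three. Gain: a commercial bromophenol. Demand: none beyond clean O-alkylation.

## Other disconnections considered

**Alternative 1:** The cut is through C4–C5 and C2–O1, so that C5 and O1 come together from methanol A3 and are added to the acyclic (E)-enoyl pyrazole A2, in which both arenes (as acetates) are already in place.
- Forward key step: the hydroxymethyl radical formed from A3 by hydrogen-atom abstraction would add to C4 of A2, which is held in two-point fashion by a chiral Lewis acid. The C3 radical is then reduced and protonated, and the new hydroxyl displaces the pyrazole to close lactone A1 as a mixture of C3 epimers.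
- In its favour: the ring, the C4–C5 bond and the C4 stereocentre come from one operation on a precursor that holds the whole skeleton but C5. The C1 unit is as cheap as possible, and the acetates come off by mild solvolysis. On step economy after the key step this plan is the better of the two. On C3 it is the equal of the chosen plan, since both leave C3 to a later equilibration.
- Against it here: A2 is α-branched, and a trisubstituted acceptor with a benzyl group on C3 is slow toward a nucleophilic radical and crowded at the Lewis acid, so facial control at C4 is less secure than for α-unsubstituted acceptors. The C–H bonds at C7' of A2 are allylic and benzylic at once, those at C7 are benzylic, and both compete with A3 for the abstracting radical. The C3=C4 double bond can move into conjugation with ring B. The stereodefined trisubstituted alkene must also be built first.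
- Comparison: structurally, A1 carries no extra carboxyl group, whereas the chosen plan pays for its symmetry with a decarboxylation. Mechanistically, the chosen plan uses a closed-shell, ion-paired opening of an achiral substrate with no competing C–H sites, which is why it is preferred although it is longer.

**Alternative 2:** The cuts are C3–C4 and C3–C7, both at the central carbon of dimethyl malonate A6, which links the ring B allyl carbonate A5 and the ring A benzyl chloride 11.
- Forward key step: iridium-catalysed allylic alkylation with a chiral phosphoramidite ligand would send the anion of A6 to the substituted terminus of the π-allyl from A5 and so create C4. The mono-alkylated malonate would then be deprotonated and benzylated by 11 in the same flask to give A4. No ring closes.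
- In its favour: branched-selective iridium allylation of malonates is among the most dependable enantioselective C–C bond formations. The C4 stereocentre appears in a product with no free hydroxyl and no acyl-migration pathway. Each arene again enters by a separate, regiochemically unambiguous operation. On reliability of the stereodefining event and on configurational robustness of its product this alternative is the better plan; on convergence it is the equal of the chosen one.
- Against it here: the allyl terminus of A5 bears a CH2-aryl group whose hydrogens are both allylic and benzylic, so isomerisation toward the conjugated styrene competes, and the branched preference should be lower than for aryl-substituted allyl carbonates. The second alkylation must form a quaternary carbon next to the new tertiary centre. The vinyl group of A4 is only a masked C5, so oxidative cleavage of the alkene in the presence of three electron-rich arenes, reduction, lactonisation, Krapcho-type removal of the second ester and hydrogenolysis must follow. A5 must be prepared beforehand.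
- Comparison: structurally, the chosen plan closes the lactone in the step that sets C4 and leaves C7' at the right oxidation level for coupling, whereas A4 needs C5 adjusted by loss of a carbon. Mechanistically, the alternative stands on better-charted ground. In step count the two are close, and the chosen route avoids the alkene cleavage, the most hazardous and least chemoselective operation of the alternative.

**Alternative 3:** The cuts are C2–O1 and C2–C3, so that C2 is supplied as carbon monoxide A9 to the homopropargylic alcohol A8, whose alkyne carbons are the future C3 and C7.
- Forward key step: palladium-catalysed cyclocarbonylation would join the hydroxyl of A8, A9 and the aryl alkyne. An alkoxycarbonylpalladium species adds syn across the triple bond and protonolysis releases the (E)-α-benzylidene lactone A7.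
- In its favour: the lactone ring and both bonds to C2 form in one step from a C1 feedstock, and one catalytic hydrogenation could afterwards saturate C3=C7 and remove all three benzyl groups. On step economy after the key step this alternative is the better one. It is the equal of the chosen plan in leaving C3 to later control.
- Against it here: the key step creates no stereocentre, so C4 must already be present in A8, and the enantioselective problem is only moved to the synthesis of an α-branched homopropargylic alcohol. Hydrogenation of A7 should add hydrogen anti to the C4 substituent and so give the cis lactone first; a base equilibration would still be needed, now on the unprotected triphenol. Oxypalladation of the alkyne by the hydroxyl competes with carbonylation, and the electron-rich, ortho-substituted aryl group slows insertion. A9 is a toxic gas used under pressure.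
- Comparison: structurally, the chosen plan needs an extra carboxyl group and a decarboxylation that A7 avoids. Mechanistically, it builds C4 catalytically from an achiral precursor in the ring-forming step, which the alternative cannot do. The shorter finish of the alternative is outweighed by the open origin of C4 and the handling of A9.

Key step: step 8

Assumption: which enantiomer of the phosphoric acid leads to the 4S series of 14 cannot be deduced with confidence for an ester nucleophile; both are commercially available, and the one that proves to deliver this series would be used.

Remarks on structures and design: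
- The descriptors were re-derived from the structures. (4S) in 14 and (4R) in 15 and 18 to 22 describe the same spatial arrangement at C4; the change is one of CIP priority only. No correction to the structures of 13 and 14 was needed.
- The two esters of 13 are kept identical because this is what makes 13 achiral.
- Benzyl ethers are kept because they survive every step and leave together at the end.
- The ring A electrophile is used as the chloride, made and consumed without storage, because the corresponding bromide of so electron-rich a ring is prone to self-alkylation.

## Steps

Step 1
Reactants: 1 oxetan-3-one; 2 di-tert-butyl malonate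
Product: 3 di-tert-butyl 2-(oxetan-3-ylidene)malonate
Conditions: TiCl4, pyridine, THF, 0 °C to rt
Reagents that add atoms: none
Why: Titanium-mediated Knoevenagel condensation: the pyridine-buffered TiCl4–THF complex forms the titanium enolate of 2, which adds to the strained, highly electrophilic ketone, and the titanium alkoxide is then eliminated. Pyridine keeps the medium non-acidic so that the oxetane and the tert-butyl esters should persist; no stereocentre is formed.

Step 2
Reactants: 3 di-tert-butyl 2-(oxetan-3-ylidene)malonate
Product: 4 di-tert-butyl 2-(oxetan-3-yl)malonate
Conditions: NaBH4, EtOH, 0 °C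
Reagents that add atoms: none
Why: Conjugate reduction of an alkylidene malonate: hydride adds to the oxetane carbon of the doubly activated alkene and ethanol protonates the malonate enolate. tert-Butyl esters and the oxetane are inert to borohydride, and the new CH is not stereogenic because the oxetane is symmetric.

Step 3
Reactants: 5 2-methoxyresorcinol (2-methoxybenzene-1,3-diol)
Product: 6 1,3-bis(benzyloxy)-2-methoxybenzene
Conditions: BnBr, K2CO3, MeCN, 80 °C
Reagents that add atoms: benzyl bromide BrCc1ccccc1
Why: Williamson ether synthesis on both phenols; carbonate in acetonitrile is sufficient for phenoxide formation and avoids hydride bases and amide solvents.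

Step 4
Reactants: 6 1,3-bis(benzyloxy)-2-methoxybenzene
Product: 8 2,4-bis(benzyloxy)-3-methoxybenzaldehyde, via aryl iminium chloride 7 (not isolated)
Conditions: POCl3, DMF, 0 °C to 70 °C; then ice-water
Reagents that add atoms: N,N-dimethylformamide CN(C)C=O (formyl carbon); water O (carbonyl oxygen)
Why: Vilsmeier–Haack formylation: the chloroiminium ion attacks C4 of 6, which is para to one benzyloxy group and ortho to the other; C4 and C6 are equivalent by symmetry and C5 is meta to both benzyloxy groups, so one regioisomer is expected. Hydrolysis of iminium salt 7 on work-up gives the aldehyde.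

Step 5
Reactants: 8 2,4-bis(benzyloxy)-3-methoxybenzaldehyde
Product: 9 [2,4-bis(benzyloxy)-3-methoxyphenyl]methanol
Conditions: NaBH4, MeOH/THF, 0 °C
Reagents that add atoms: none
Why: Borohydride reduction of an aromatic aldehyde to the benzyl alcohol; ethers are unaffected.

Step 6
Reactants: 9 [2,4-bis(benzyloxy)-3-methoxyphenyl]methanol
Product: 11 1,3-bis(benzyloxy)-4-(chloromethyl)-2-methoxybenzene, via mesylate 10 (not isolated)
Conditions: MsCl, Et3N, CH2Cl2, 0 °C to rt; crude product used at once
Reagents that add atoms: methanesulfonyl chloride CS(=O)(=O)Cl (supplies the chlorine)
Why: Sulfonylation followed by chloride displacement: the mesylate of so electron-rich a benzyl alcohol is displaced in the flask by the chloride of the triethylammonium chloride formed alongside it. The chloride is preferred to the bromide because it is less prone to self-alkylation, and it is not stored.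

Step 7
Reactants: 4 di-tert-butyl 2-(oxetan-3-yl)malonate; 11 1,3-bis(benzyloxy)-4-(chloromethyl)-2-methoxybenzene
Product: 13 di-tert-butyl 2-[2,4-bis(benzyloxy)-3-methoxybenzyl]-2-(oxetan-3-yl)malonate, via potassium enolate 12 (not isolated)
Conditions: KOtBu, THF, 0 °C; then 11, Bu4NI (cat.), 0 °C to 40 °C
Reagents that add atoms: none
Why: Malonate C-alkylation (SN2 with in situ Finkelstein activation): enolate 12 has one acidic position left and meets a strongly activated benzylic electrophile. KOtBu in THF avoids hydrogen evolution and hydride bases in amide solvents; 13 is achiral, because a mirror plane exchanges its two esters and its two oxetane CH2 groups.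

Step 8
Reactants: 13 di-tert-butyl 2-[2,4-bis(benzyloxy)-3-methoxybenzyl]-2-(oxetan-3-yl)malonate
Product: 14 tert-butyl (4S)-3-[2,4-bis(benzyloxy)-3-methoxybenzyl]-4-(hydroxymethyl)-2-oxotetrahydrofuran-3-carboxylate (either configuration at C3)
Conditions: TRIP phosphoric acid [3,3'-bis(2,4,6-triisopropylphenyl)-1,1'-binaphthyl-2,2'-diyl hydrogen phosphate] (10 mol %, enantiomer giving the (4S) product), 4 Å MS, toluene, 40–60 °C
Reagents that add atoms: none
Why: The chiral phosphoric acid hydrogen-bonds to the oxetane oxygen of achiral 13 while its phosphoryl oxygen orients the substrate in the binaphthyl pocket. The carbonyl oxygen of one tert-butyl ester then attacks one of the two enantiotopic oxetane CH2 groups in an SN2 fashion, forming the O1–C5 bond and releasing the other arm as the C7' hydroxyl. The resulting tert-butoxy-substituted cyclic oxocarbenium ion, paired with the chiral phosphate, loses isobutylene in an E1 step, which gives the lactone carbonyl and returns the proton to the catalyst. The closest known reaction type is the chiral phosphoric acid catalysed intramolecular desymmetrisation of 3-substituted oxetanes by tethered oxygen and nitrogen nucleophiles, taken together with the familiar acid-promoted lactonisation of tert-butyl esters onto strained cyclic ethers. The γ-lactone closes in the 5-exo-tet mode. C4 is set by which enantiotopic CH2 is attacked, which the catalyst pocket decides (4S in 14, the arrangement that becomes 4R in 22), and C3 is set by which of the two enantiotopic esters attacks, is formed as either epimer and is of no consequence because it is reset in step 12. The step needs enantiotopic-group selectivity and chemoselectivity for the ester oxygen over ring A: the fully substituted C3 holds an ester carbonyl near each CH2 (Thorpe–Ingold effect), the only arene carbon able to reach the oxetane (C6 of ring A) is meta to both benzyloxy groups, and 13 has no acidic proton to drive an uncatalysed racemic opening. Release of the oxetane ring strain makes the opening irreversible.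

Step 9
Reactants: 14 tert-butyl (4S)-3-[2,4-bis(benzyloxy)-3-methoxybenzyl]-4-(hydroxymethyl)-2-oxotetrahydrofuran-3-carboxylate
Product: 15 tert-butyl (4R)-3-[2,4-bis(benzyloxy)-3-methoxybenzyl]-4-(iodomethyl)-2-oxotetrahydrofuran-3-carboxylate (either configuration at C3)
Conditions: PPh3, I2, imidazole, CH2Cl2, 0 °C; 14 added to the preformed reagent directly after a short silica plug
Reagents that add atoms: iodine [I][I]
Why: Appel iodination: the alkoxyphosphonium ion at C7' is displaced by iodide in an SN2 step that does not involve C4. Doing this at once removes the free hydroxyl before acyl migration between the two oxygen arms can erode C4.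

Step 10
Reactants: 16 4-bromo-2-methoxyphenol
Product: 17 1-(benzyloxy)-4-bromo-2-methoxybenzene
Conditions: BnBr, K2CO3, MeCN, 80 °C
Reagents that add atoms: benzyl bromide BrCc1ccccc1
Why: Williamson ether synthesis; the bromine para to the oxygen fixes the later attachment point of C7' on ring B.

Step 11
Reactants: 15 tert-butyl (4R)-3-[2,4-bis(benzyloxy)-3-methoxybenzyl]-4-(iodomethyl)-2-oxotetrahydrofuran-3-carboxylate; 17 1-(benzyloxy)-4-bromo-2-methoxybenzene
Product: 18 tert-butyl (4R)-3-[2,4-bis(benzyloxy)-3-methoxybenzyl]-4-[4-(benzyloxy)-3-methoxybenzyl]-2-oxotetrahydrofuran-3-carboxylate (either configuration at C3)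
Conditions: NiBr2(dme) (10 mol %), 4,4'-di-tert-butyl-2,2'-bipyridine (10 mol %), Zn dust, NaI (cat.), DMA, 40 °C
Reagents that add atoms: none
Why: Nickel-catalysed reductive cross-electrophile coupling: zerovalent nickel, formed from divalent NiBr2(dme) by zinc, inserts into the C–Br bond of 17, the C7' radical generated from 15 by halogen abstraction is captured at nickel, and reductive elimination forms the C7'–aryl bond. The radical sits on C7' only, so C4 is untouched; lactone, tert-butyl ester and benzyl ethers are tolerated under these mild reducing conditions.

Step 12
Reactants: 18 tert-butyl (4R)-3-[2,4-bis(benzyloxy)-3-methoxybenzyl]-4-[4-(benzyloxy)-3-methoxybenzyl]-2-oxotetrahydrofuran-3-carboxylate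
Product: 21 (3R,4R)-3-[2,4-bis(benzyloxy)-3-methoxybenzyl]-4-[4-(benzyloxy)-3-methoxybenzyl]dihydrofuran-2(3H)-one, via carboxylic acid 19 (not isolated), via C3-epimeric lactone 20 (not isolated)
Conditions: TsOH·H2O (10 mol %), toluene, 100 °C, N2 sweep; then DBU (1.2 equiv), 110 °C
Reagents that add atoms: none
Why: Acid-catalysed tert-butyl ester cleavage (E1 loss of isobutylene, swept out as a gas) gives the malonic-type acid 19, which decarboxylates through the lactone enol to 20, and DBU then equilibrates C3 through the enolate. With C4 fixed as R, the trans lactone (3R) is the thermodynamically preferred epimer, so C3 is set here under thermodynamic control.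

Step 13
Reactants: 21 (3R,4R)-3-[2,4-bis(benzyloxy)-3-methoxybenzyl]-4-[4-(benzyloxy)-3-methoxybenzyl]dihydrofuran-2(3H)-one
Product: 22 (3R,4R)-3-(2,4-dihydroxy-3-methoxybenzyl)-4-(4-hydroxy-3-methoxybenzyl)dihydrofuran-2(3H)-one
Conditions: H2 (1 atm), Pd/C (10 wt %), EtOAc/EtOH, rt
Reagents that add atoms: none
Why: Heterogeneous hydrogenolysis cleaves the three aryl O–benzyl bonds; C7 and C7' are benzylic C–C positions and are not cleaved, and the neutral conditions leave the lactone and both stereocentres unchanged.

## Compound list

1 | oxetan-3-one | O=C1COC1 | starting material
2 | di-tert-butyl malonate | CC(C)(C)OC(=O)CC(=O)OC(C)(C)C | starting material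
3 | di-tert-butyl 2-(oxetan-3-ylidene)malonate | CC(C)(C)OC(=O)C(=C1COC1)C(=O)OC(C)(C)C | intermediate
4 | di-tert-butyl 2-(oxetan-3-yl)malonate | CC(C)(C)OC(=O)C(C1COC1)C(=O)OC(C)(C)C | intermediate
5 | 2-methoxyresorcinol (2-methoxybenzene-1,3-diol) | COc1c(O)cccc1O | starting material
6 | 1,3-bis(benzyloxy)-2-methoxybenzene | COc1c(OCc2ccccc2)cccc1OCc1ccccc1 | intermediate
7 | N-[2,4-bis(benzyloxy)-3-methoxybenzylidene]-N-methylmethanaminium chloride | C[N+](C)=Cc1ccc(OCc2ccccc2)c(OC)c1OCc1ccccc1.[Cl-] | intermediate
8 | 2,4-bis(benzyloxy)-3-methoxybenzaldehyde | O=Cc1ccc(OCc2ccccc2)c(OC)c1OCc1ccccc1 | intermediate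
9 | [2,4-bis(benzyloxy)-3-methoxyphenyl]methanol | OCc1ccc(OCc2ccccc2)c(OC)c1OCc1ccccc1 | intermediate
10 | 2,4-bis(benzyloxy)-3-methoxybenzyl methanesulfonate | CS(=O)(=O)OCc1ccc(OCc2ccccc2)c(OC)c1OCc1ccccc1 | intermediate
11 | 1,3-bis(benzyloxy)-4-(chloromethyl)-2-methoxybenzene (2,4-bis(benzyloxy)-3-methoxybenzyl chloride) | ClCc1ccc(OCc2ccccc2)c(OC)c1OCc1ccccc1 | intermediate
12 | potassium enolate of 4 (potassium 1,3-di-tert-butoxy-2-(oxetan-3-yl)-3-oxoprop-1-en-1-olate) | CC(C)(C)OC(=O)C(C1COC1)=C([O-])OC(C)(C)C.[K+] | intermediate
13 | di-tert-butyl 2-[2,4-bis(benzyloxy)-3-methoxybenzyl]-2-(oxetan-3-yl)malonate | CC(C)(C)OC(=O)C(Cc1ccc(OCc2ccccc2)c(OC)c1OCc1ccccc1)(C1COC1)C(=O)OC(C)(C)C | intermediate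
14 | tert-butyl (4S)-3-[2,4-bis(benzyloxy)-3-methoxybenzyl]-4-(hydroxymethyl)-2-oxotetrahydrofuran-3-carboxylate, either configuration at C3 | OC[C@H]1COC(=O)C1(Cc1ccc(OCc2ccccc2)c(OC)c1OCc1ccccc1)C(=O)OC(C)(C)C | intermediate
15 | tert-butyl (4R)-3-[2,4-bis(benzyloxy)-3-methoxybenzyl]-4-(iodomethyl)-2-oxotetrahydrofuran-3-carboxylate, either configuration at C3 | IC[C@H]1COC(=O)C1(Cc1ccc(OCc2ccccc2)c(OC)c1OCc1ccccc1)C(=O)OC(C)(C)C | intermediate
16 | 4-bromo-2-methoxyphenol | COc1cc(Br)ccc1O | starting material
17 | 1-(benzyloxy)-4-bromo-2-methoxybenzene | COc1cc(Br)ccc1OCc1ccccc1 | intermediate
18 | tert-butyl (4R)-3-[2,4-bis(benzyloxy)-3-methoxybenzyl]-4-[4-(benzyloxy)-3-methoxybenzyl]-2-oxotetrahydrofuran-3-carboxylate, either configuration at C3 | COc1cc(C[C@H]2COC(=O)C2(Cc2ccc(OCc3ccccc3)c(OC)c2OCc2ccccc2)C(=O)OC(C)(C)C)ccc1OCc1ccccc1 | intermediate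
19 | (4R)-3-[2,4-bis(benzyloxy)-3-methoxybenzyl]-4-[4-(benzyloxy)-3-methoxybenzyl]-2-oxotetrahydrofuran-3-carboxylic acid, either configuration at C3 | COc1cc(C[C@H]2COC(=O)C2(Cc2ccc(OCc3ccccc3)c(OC)c2OCc2ccccc2)C(=O)O)ccc1OCc1ccccc1 | intermediate
20 | (4R)-3-[2,4-bis(benzyloxy)-3-methoxybenzyl]-4-[4-(benzyloxy)-3-methoxybenzyl]dihydrofuran-2(3H)-one, mixture of C3 epimers | COc1cc(C[C@H]2COC(=O)C2Cc2ccc(OCc3ccccc3)c(OC)c2OCc2ccccc2)ccc1OCc1ccccc1 | intermediate
21 | (3R,4R)-3-[2,4-bis(benzyloxy)-3-methoxybenzyl]-4-[4-(benzyloxy)-3-methoxybenzyl]dihydrofuran-2(3H)-one | COc1cc(C[C@H]2COC(=O)[C@@H]2Cc2ccc(OCc3ccccc3)c(OC)c2OCc2ccccc2)ccc1OCc1ccccc1 | intermediate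
22 | (3R,4R)-3-(2,4-dihydroxy-3-methoxybenzyl)-4-(4-hydroxy-3-methoxybenzyl)dihydrofuran-2(3H)-one | COc1cc(C[C@H]2COC(=O)[C@@H]2Cc2ccc(O)c(OC)c2O)ccc1O | target

## Step count and least certain steps

Total step count: 13. Longest linear sequence: 10 steps (steps 3, 4, 5, 6, 7, 8, 9, 11, 12, 13, from 5).

**Step 8 (key step).**
- Most likely to go wrong: insufficient activation. An ester carbonyl oxygen is a much weaker nucleophile than the alcohols and amines usually tethered to such oxetanes, so a phosphoric acid may turn over only under forcing conditions, at which discrimination between the two CH2 groups falls. A second hazard is erosion of C4 after the event, by acid-catalysed acyl migration between the two oxygen arms or by a second lactonisation of the residual ester onto the freed hydroxyl, which would destroy the chirality.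
- Fallback: the enantio-determining event is moved to an intermolecular halide opening of known type. From 13, opening with bromotrimethylsilane under a chiral squaramide hydrogen-bond-donor catalyst should give di-tert-butyl 2-[2,4-bis(benzyloxy)-3-methoxybenzyl]-2-[(2S)-1-bromo-3-(trimethylsilyloxy)propan-2-yl]malonate F1. Warming F1 in MeCN lets an ester carbonyl oxygen displace bromide (5-exo-tet, the tert-butyl group leaving as its bromide) to give tert-butyl (4R)-3-[2,4-bis(benzyloxy)-3-methoxybenzyl]-2-oxo-4-[(trimethylsilyloxy)methyl]tetrahydrofuran-3-carboxylate F2. Mild acidic aqueous work-up removes the silyl group and the route is rejoined at 14.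

**Step 11.**
- Most likely to go wrong: slow oxidative addition of the electron-rich aryl bromide relative to consumption of the alkyl iodide, so that hydrodehalogenation or dimerisation of the alkyl partner takes over. Intramolecular displacement of iodide by the neighbouring ester is a further drain on warming.
- Fallback: the two activation events are separated. From 15, zinc insertion (Zn dust, LiCl, THF) should give the alkylzinc iodide tert-butyl (4R)-3-[2,4-bis(benzyloxy)-3-methoxybenzyl]-4-[(iodozincio)methyl]-2-oxotetrahydrofuran-3-carboxylate F3. Negishi coupling of F3 with 17 under Pd(OAc)2 and SPhos in THF rejoins the route at 18.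

**Step 12.**
- Most likely to go wrong: electrophilic attack of tert-butyl or benzyl cations on the electron-rich rings in hot sulfonic acid (Friedel–Crafts alkylation, benzyl transfer), and incomplete equilibration to the trans lactone.
- Fallback: the protic acid is avoided altogether. From 18, TMSOTf and 2,6-lutidine in CH2Cl2 at 0 °C should exchange the tert-butyl group for silicon and give trimethylsilyl (4R)-3-[2,4-bis(benzyloxy)-3-methoxybenzyl]-4-[4-(benzyloxy)-3-methoxybenzyl]-2-oxotetrahydrofuran-3-carboxylate F4, the hindered base taking up the proton. Aqueous work-up hydrolyses F4 and rejoins the route at 19, which is decarboxylated and equilibrated with DBU in hot toluene as in the second half of step 12.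

**Step 1.**
- Most likely to go wrong: Lewis-acid opening or oligomerisation of the oxetanone, cleavage of the tert-butyl esters by TiCl4, or stalling at the aldol stage with the bulky malonate.
- Fallback: the second ester is introduced last. From 1, Wittig olefination with tert-butyl (triphenylphosphoranylidene)acetate in CH2Cl2 should give tert-butyl 2-(oxetan-3-ylidene)acetate F5. Hydrogenation (H2, Pd/C, EtOAc) gives tert-butyl 2-(oxetan-3-yl)acetate F6. The lithium enolate of F6 (LiHMDS, 2 equiv, THF, −78 °C) is C-acylated with di-tert-butyl dicarbonate in a Claisen-type acylation, rejoining the route at 4.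

**Step 7.**
- Most likely to go wrong: self-alkylation and oligomerisation of the very electron-rich benzyl chloride before it meets the hindered tertiary enolate, and slow formation of the quaternary carbon.
- Fallback: the labile halide is replaced by a bench-stable electrophile that is ionised only at the metal. From 9, methyl chloroformate and pyridine should give 2,4-bis(benzyloxy)-3-methoxybenzyl methyl carbonate F7. Palladium-catalysed benzylic substitution of F7 with 4 ([Pd(C3H5)(cod)]BF4 with a wide-bite-angle bisphosphine, toluene, 80 °C), in which the methoxide released on ionisation acts as the base, rejoins the route at 13.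

## Further compounds

F1 | step 8 | di-tert-butyl 2-[2,4-bis(benzyloxy)-3-methoxybenzyl]-2-[(2S)-1-bromo-3-(trimethylsilyloxy)propan-2-yl]malonate | C[Si](C)(C)OC[C@@H](CBr)C(Cc1ccc(OCc2ccccc2)c(OC)c1OCc1ccccc1)(C(=O)OC(C)(C)C)C(=O)OC(C)(C)C
F2 | step 8 | tert-butyl (4R)-3-[2,4-bis(benzyloxy)-3-methoxybenzyl]-2-oxo-4-[(trimethylsilyloxy)methyl]tetrahydrofuran-3-carboxylate, either configuration at C3 | C[Si](C)(C)OC[C@H]1COC(=O)C1(Cc1ccc(OCc2ccccc2)c(OC)c1OCc1ccccc1)C(=O)OC(C)(C)C
F3 | step 11 | tert-butyl (4R)-3-[2,4-bis(benzyloxy)-3-methoxybenzyl]-4-[(iodozincio)methyl]-2-oxotetrahydrofuran-3-carboxylate, either configuration at C3 | I[Zn]C[C@H]1COC(=O)C1(Cc1ccc(OCc2ccccc2)c(OC)c1OCc1ccccc1)C(=O)OC(C)(C)C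
F4 | step 12 | trimethylsilyl (4R)-3-[2,4-bis(benzyloxy)-3-methoxybenzyl]-4-[4-(benzyloxy)-3-methoxybenzyl]-2-oxotetrahydrofuran-3-carboxylate, either configuration at C3 | COc1cc(C[C@H]2COC(=O)C2(Cc2ccc(OCc3ccccc3)c(OC)c2OCc2ccccc2)C(=O)O[Si](C)(C)C)ccc1OCc1ccccc1
F5 | step 1 | tert-butyl 2-(oxetan-3-ylidene)acetate | CC(C)(C)OC(=O)C=C1COC1
F6 | step 1 | tert-butyl 2-(oxetan-3-yl)acetate | CC(C)(C)OC(=O)CC1COC1
F7 | step 7 | 2,4-bis(benzyloxy)-3-methoxybenzyl methyl carbonate | COC(=O)OCc1ccc(OCc2ccccc2)c(OC)c1OCc1ccccc1
A1 | alternative 1 | (4R)-3-(2,4-diacetoxy-3-methoxybenzyl)-4-(4-acetoxy-3-methoxybenzyl)dihydrofuran-2(3H)-one, both C3 epimers | COc1cc(C[C@H]2COC(=O)C2Cc2ccc(OC(C)=O)c(OC)c2OC(C)=O)ccc1OC(C)=O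
A2 | alternative 1 | (E)-2-(2,4-diacetoxy-3-methoxybenzyl)-4-(4-acetoxy-3-methoxyphenyl)-1-(3,5-dimethyl-1H-pyrazol-1-yl)but-2-en-1-one | COc1cc(C/C=C(\Cc2ccc(OC(C)=O)c(OC)c2OC(C)=O)C(=O)n2nc(C)cc2C)ccc1OC(C)=O
A3 | alternative 1 | methanol | CO
A4 | alternative 2 | dimethyl (S)-2-[2,4-bis(benzyloxy)-3-methoxybenzyl]-2-{1-[4-(benzyloxy)-3-methoxyphenyl]but-3-en-2-yl}malonate | COc1cc(C[C@@H](C=C)C(Cc2ccc(OCc3ccccc3)c(OC)c2OCc2ccccc2)(C(=O)OC)C(=O)OC)ccc1OCc1ccccc1
A5 | alternative 2 | (E)-4-[4-(benzyloxy)-3-methoxyphenyl]but-2-en-1-yl methyl carbonate | COC(=O)OC/C=C/Cc1ccc(OCc2ccccc2)c(OC)c1
A6 | alternative 2 | dimethyl malonate | COC(=O)CC(=O)OC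
A7 | alternative 3 | (R,E)-3-[2,4-bis(benzyloxy)-3-methoxybenzylidene]-4-[4-(benzyloxy)-3-methoxybenzyl]dihydrofuran-2(3H)-one | COc1cc(C[C@H]2COC(=O)/C2=C/c2ccc(OCc3ccccc3)c(OC)c2OCc2ccccc2)ccc1OCc1ccccc1
A8 | alternative 3 | (R)-2-[4-(benzyloxy)-3-methoxybenzyl]-4-[2,4-bis(benzyloxy)-3-methoxyphenyl]but-3-yn-1-ol | COc1cc(C[C@@H](CO)C#Cc2ccc(OCc3ccccc3)c(OC)c2OCc2ccccc2)ccc1OCc1ccccc1
A9 | alternative 3 | carbon monoxide | [C-]#[O+]
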